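The runs are simulated on assumed constants.

The charge of starting material is 30.4 times what a saturated solution holds of gas, so if each target takes up one gas, one filling of the solution carries 3.29 % of the charge to target, and the solution has to be refilled as the run goes on.

- gamma: starting material 0.073 M; rival reagent 0.0876 M; gas 2.4 mM (held); the very flask that is asked about, followed so far
- flask: starting material 0.073 M; rival reagent 0.0876 M; gas 2.4 mM (held); time 40 h

gamma run (percent of the starting material charged)

| time / h | target / % |
|---|---|
| 0.417 | 1.7 |
| 0.833 | 3.7 |
| 2.00 | 10.2 |
| 5.00 | 23.6 |

(readings scatter by 0.3 percentage points)

1. the moment within 40 h at which there is most target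
2. the amount of target, in percent of the starting material charged, at that time
3. the first time at which target reaches 24 %, in the same percent

- at the start none of the gas is in solution
- a reading or a percentage of target counts all its forms, free or not

The bench rule says that gas held at saturation is a constant, which makes the loss of starting material pseudo-first-order. You can test that rule with a ratio. Between the second and third readings, target rises at

r = 4.07 mM h⁻¹

and that rate uses up a saturated solution in

τ = csat / r = 0.590 h

This is the drain time: the dissolved gas at saturation divided by the rate at which target forms. The rule needs refilling much quicker than τ. But the flask starts with no gas in solution, and the readings are still picking up to 0.833 h, which is 1.41 drain times. So refilling looks no quicker than draining, and the rule stops here.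

My reckoning takes the dissolved gas as settled where inflow meets use, with τ serving as the refill time too:

inflow = (csat − c gas) / τ

Separately, the slope between the last two readings puts 24 % at 5.09 h.

The forecast gave 28 h, 60 % and 5.1 h, holding that “the target is slowly consumed”. The flask gives 18.4 h, 48.9 % and 5.01 h.

    gas ⇌ partner, rate k1*(csat - [partner]) (kL = 0.0308 min⁻¹)
    starting material + target ⇌ idle adduct, settled at all times (K = 33.0 M⁻¹)
    starting material + partner → target (k = 3.39 M⁻¹ min⁻¹)
    starting material + rival reagent → side product (k = 0.0202 M⁻¹ min⁻¹)
    target → over-reaction product (k = 2.45 × 10⁻⁴ min⁻¹)

In this flask partner, the dissolved gas, stood at 5.18 × 10⁻⁴ M after 4.00 h, under the saturation value of 2.4 mM, and at 6.38 h it was made 1.04 times as fast as it was used, with a half-life against the target step of 0.18 h, shorter than τ. Carried from that state to the neighbour flask of the same recipe read at 10 h, the inflow at τ, less what stayed as partner, gives 20 percentage points more target and over-reaction product together, and that flask stands 23 points higher.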